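**Plan**

- Atom labels: olefin C1(Me)=C2; ring A C2–C3–C4(OH)–C5(Me)–C6; ring B C1–C2–C6–C7(OH)–C8(Me)–C17–C18–C19; ring C C8–C9–C10–C11(Me)–C16–C17; ring D C11–C12–C13–C14(Me2)–C15–C16.
- Enabling feature: C19 is an unbranched CH2 of ring B bonded to olefinic C1, and C1 is exocyclic to ring A. The C19–C1 bond can therefore be made last, from a primary alkylborane (vinyl group on C17 of ring C) and a C1 iodide whose Z geometry is fixed on ring A beforehand.
- Cuts: C19–C1 (ring B); C2–C3 (ring A, silyl enol ether onto the C1≡C2 alkyne); C6–C2, C5–Me and C6–C7 (on a trans-butyrolactone C4(=O)–O–C7); C8–C7 ([2,3] shift); C10–C11 and C16–C17 (ring C, Robinson annulation).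
- Forward order: ring D is bought, ring C is annulated, C17 and C8 are substituted, the lactone is built on C7 and opened, ring A closes with gold, ring B closes last with palladium.
- Stereochemistry: C11 from a chiral imine; C16/C17 from metal–ammonia reduction and equilibration; C8 from suprafacial [2,3] transfer off the C10 β-carbinol; C6/C7 from an auxiliary-controlled syn-aldol; C5 from trans alkylation of the lactone; C4 from hydride addition then inversion; olefin geometry from anti carboauration.

Key step: step 29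

Remark (assumption): β is the face of rings C/D that carries the C11 methyl group; any minor enantiomer that passes step 2 becomes a separable diastereomer in step 14, so full enantiomeric purity is assumed from 24 on.

**Route**

Step 1
Reactants: 1 3,3-dimethylcyclohexanone
Product: 2 rac-2,5,5-trimethylcyclohexanone
Conditions: LiN(i-Pr)2, THF, −78 °C; MeI, −78 to 0 °C
Reagents that add atoms: iodomethane, CI
Why: Kinetic enolate alkylation: the amide base removes a proton from C6, the α-carbon remote from the gem-dimethyl group (C2 is neopentyl), and the enolate is methylated; the new centre is racemic and is erased in step 2.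

Step 2
Reactants: 2 rac-2,5,5-trimethylcyclohexanone; 3 (R)-1-phenylethylamine; 4 methyl vinyl ketone
Product: 8 (S)-4a,7,7-trimethyl-4,4a,5,6,7,8-hexahydronaphthalen-2(3H)-one (rings C/D; C8 ketone; C16=C17; C11 methyl), via imine 5 (not isolated), via Michael adduct imine 6 (not isolated), via diketone 7 (not isolated)
Conditions: 3, TsOH (cat.), toluene, reflux (Dean–Stark); 4, THF, 40 °C; 10% aq. AcOH, rt; then NaOMe, MeOH, 60 °C
Reagents that add atoms: none
Why: Asymmetric Robinson annulation: the chiral imine reacts through its more substituted secondary enamine in an aza-ene-like Michael addition to 4 on the face away from the phenyl group, which by analogy with 2-methylcyclohexanone should set quaternary C11 as S, and after hydrolysis the methyl ketone closes ring C by aldol condensation.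

Step 3
Reactants: 8 (S)-octalone
Product: 9 trans-fused decalone with C8 ketone, 17α-hydroxymethyl (equatorial), 16α-H, 11β-methyl
Conditions: Li, NH3/THF, t-BuOH (1 equiv), −78 °C; isoprene; NH3 removed; CH2O (gas), THF, −78 °C; aq. NH4Cl
Reagents that add atoms: formaldehyde, C=O
Why: Dissolving-metal reduction of the enone gives the trans-fused lithium enolate (axial protonation at C16, anti to the C11 methyl), and this regiodefined C17 enolate is trapped by formaldehyde in an aldol addition on the α face, the hydroxymethyl group ending equatorial (thermodynamic and α-epimerisable).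

Step 4
Reactants: 9 hydroxymethyl decalone
Product: 10 tert-butyldimethylsilyl ether of 9
Conditions: t-BuMe2SiCl, imidazole, DMF, rt
Reagents that add atoms: tert-butyldimethylsilyl chloride, CC(C)(C)[Si](C)(C)Cl
Why: Standard silylation of the primary alcohol, which masks C18 until the vinyl group is needed.

Step 5
Reactants: 10 silyloxymethyl decalone
Product: 12 C9=C10 enone (C8 ketone), via trimethylsilyl enol ether 11 (not isolated)
Conditions: LiN(i-Pr)2, THF, −78 °C; Me3SiCl; then Pd(OAc)2 (1.1 equiv), MeCN, rt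
Reagents that add atoms: chlorotrimethylsilane, C[Si](C)(C)Cl (its atoms stay only in 11)
Why: Saegusa–Ito oxidation: kinetic deprotonation at C9 (C17 is tertiary and hindered) gives the less substituted silyl enol ether, which Pd(OAc)2 dehydrogenates to the enone.

Step 6
Reactants: 12 enone
Product: 13 tertiary allylic alcohol (C8 methyl carbinol, C9=C10; both C8 epimers)
Conditions: MeLi, CeCl3, THF, −78 °C; aq. NH4Cl
Reagents that add atoms: methyllithium, [Li]C
Why: 1,2-Addition of the hard methyl nucleophile to the enone carbonyl; the configuration of the new carbinol is irrelevant because it is destroyed in step 7.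

Step 7
Reactants: 13 tertiary allylic alcohol
Product: 14 transposed enone (C10 ketone, C8(Me)=C9)
Conditions: pyridinium chlorochromate [C5H5NH][CrO3Cl], 4 Å molecular sieves, CH2Cl2, rt
Reagents that add atoms: pyridinium chlorochromate, [O-][Cr](=O)(=O)Cl.c1cc[nH+]cc1 (the C10 oxygen)
Why: Dauben–Michno oxidative transposition: the tertiary allyl chromate undergoes a [3,3] shift to C10 and is oxidised there, which places the oxygen next to quaternary C11 and leaves the methyl group on olefinic C8.

Step 8
Reactants: 14 transposed enone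
Product: 15 allylic alcohol with 10β-OH (cis to the C11 methyl)
Conditions: NaBH4, CeCl3·7H2O, MeOH, −78 °C
Reagents that add atoms: none
Why: Luche 1,2-reduction: hydride approaches C10 axially from the α face, away from the adjacent axial C11 methyl, so the hydroxyl should come out β.

Step 9
Reactants: 15 allylic alcohol
Product: 16 (tributylstannyl)methyl ether of 15
Conditions: KH, Bu3SnCH2I, 18-crown-6 (cat.), THF, 0 °C to rt
Reagents that add atoms: (iodomethyl)tributylstannane, CCCC[Sn](CCCC)(CCCC)CI
Why: Williamson etherification of the potassium alkoxide with the reactive iodomethylstannane, the first stage of a Still–Wittig sequence.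

Step 10
Reactants: 16 stannylmethyl ether
Product: 17 homoallylic alcohol with quaternary C8 (8β-CH2OH = C7, 8α-methyl) and C9=C10
Conditions: n-BuLi, THF, −78 to −20 °C; aq. NH4Cl
Reagents that add atoms: none
Why: Still–Wittig [2,3]-sigmatropic rearrangement: tin–lithium exchange gives an α-alkoxymethyllithium whose carbon is delivered suprafacially from the β oxygen on C10 to C8, creating quaternary C8 with C7 on the β face and the methyl on the α face.

Step 11
Reactants: 17 homoallylic alcohol
Product: 18 saturated primary alcohol (C7 = CH2OH)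
Conditions: H2 (4 atm), Pd/C, EtOAc, rt
Reagents that add atoms: none
Why: Heterogeneous hydrogenation of the only olefin, a cis-disubstituted cyclohexene; no stereocentre is formed.

Step 12
Reactants: 18 primary alcohol
Product: 19 aldehyde (C7 = CHO on quaternary C8)
Conditions: Dess–Martin periodinane, NaHCO3, CH2Cl2, rt
Reagents that add atoms: none
Why: Dess–Martin oxidation of the neopentyl alcohol to a non-enolisable aldehyde.

Step 13
Reactants: 20 (R)-4-benzyl-1,3-oxazolidin-2-one; 21 methyl 4-chloro-4-oxobutanoate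
Product: 22 (R)-4-benzyl-3-(4-methoxy-4-oxobutanoyl)-1,3-oxazolidin-2-one
Conditions: n-BuLi, THF, −78 °C; then 21
Reagents that add atoms: none
Why: N-Acylation of the lithiated oxazolidinone by the acid chloride.

Step 14
Reactants: 19 aldehyde; 22 succinyl imide
Product: 24 trans-lactone imide (lactone C4(=O)–O–C7; acyl-oxazolidinone on C6 trans to the decalin on C7), via syn-aldol adduct 23 (not isolated)
Conditions: 22, Bu2BOTf, i-Pr2NEt, CH2Cl2, −78 to 0 °C; 19, −78 to 0 °C; aq. NaH2PO4/Na2HPO4 (pH 7), MeOH; then PPTS (cat.), toluene, 60 °C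
Reagents that add atoms: none
Why: Evans syn-aldol reaction: the Z boron enolate adds through a Zimmerman–Traxler chair under control of the (R)-benzyl auxiliary, setting C6 and C7, and the γ-hydroxy ester then lactonises to the trans-disubstituted butyrolactone.

Step 15
Reactants: 24 lactone imide
Product: 25 trans-lactone acid (CO2H on C6)
Conditions: LiOH, H2O2, THF/H2O, 0 °C; Na2SO3; 1 M HCl
Reagents that add atoms: hydrogen peroxide, OO (the hydroxyl oxygen of the acid)
Why: Lithium hydroperoxide attacks the exocyclic imide carbonyl selectively and releases the auxiliary; acidification recloses any opened lactone.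

Step 16
Reactants: 25 lactone acid
Product: 26 all-trans lactone acid (C5 methyl trans to the C6 carboxyl)
Conditions: NaN(SiMe3)2 (2.2 equiv), THF, −78 °C; MeI; 1 M HCl
Reagents that add atoms: iodomethane, CI
Why: Alkylation of the lactone enolate within the carboxylate dianion: iodomethane enters anti to the neighbouring C6 carboxylate, giving the trans C5 methyl group.

Step 17
Reactants: 26 methylated lactone acid; 27 1-propynylmagnesium bromide
Product: 29 all-trans lactone with C5 methyl, C6 1-propynyl and C7 decalin, via redox-active ester 28 (not isolated)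
Conditions: N-hydroxytetrachlorophthalimide, N,N′-diisopropylcarbodiimide, DMAP (cat.), CH2Cl2, rt; then 1-propynylzinc chloride (from 27, ZnCl2, THF), NiCl2·dme (20 mol %; dme = 1,2-dimethoxyethane), 4,4′-di-tert-butyl-2,2′-bipyridine (20 mol %), THF/DMF, rt
Reagents that add atoms: N-hydroxytetrachlorophthalimide, ON1C(=O)c2c(Cl)c(Cl)c(Cl)c(Cl)c2C1=O (its atoms stay only in 28)
Why: Nickel-catalysed decarboxylative alkynylation of a redox-active ester: single-electron reduction of 28 releases CO2 and a C6 radical, which nickel captures on the face opposite the flanking C5 methyl and C7 substituents before C(sp3)–C(sp) reductive elimination, so the all-trans arrangement is kept.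

Step 18
Reactants: 29 propynyl lactone
Product: 30 C18 primary alcohol
Conditions: Bu4NF, THF, 0 °C to rt
Reagents that add atoms: none
Why: Fluoride cleaves the primary silyl ether.

Step 19
Reactants: 30 alcohol
Product: 31 C18 aldehyde (formyl group α, equatorial on C17)
Conditions: Dess–Martin periodinane, NaHCO3, CH2Cl2, rt
Reagents that add atoms: none
Why: Dess–Martin oxidation; the equatorial formyl group on C17 is the thermodynamic epimer, so no stereochemical loss is expected.

Step 20
Reactants: 31 aldehyde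
Product: 32 lactone with C17 vinyl group (C18=C19)
Conditions: Ph3PCH3Br, KOt-Bu, THF, 0 °C; then 31, 0 °C to rt
Reagents that add atoms: methyltriphenylphosphonium bromide, C[P+](c1ccccc1)(c1ccccc1)c1ccccc1.[Br-]
Why: Wittig methylenation of the aldehyde; the lactone carbonyl is inert to the non-stabilised ylide at this temperature.

Step 21
Reactants: 32 vinyl lactone
Product: 33 C7-hydroxy Weinreb amide (C4 = C(=O)N(OMe)Me)
Conditions: MeNH(OMe)·HCl, Me3Al, CH2Cl2, 0 °C to rt; aq. KNaC4H4O6
Reagents that add atoms: N,O-dimethylhydroxylamine hydrochloride, CNOC.Cl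
Why: Aluminium-amide aminolysis opens the lactone to the Weinreb amide without touching C5.

Step 22
Reactants: 33 hydroxy amide
Product: 34 C7 tert-butyldimethylsilyl ether
Conditions: t-BuMe2SiOTf, 2,6-lutidine, CH2Cl2, −78 to 0 °C
Reagents that add atoms: tert-butyldimethylsilyl triflate, CC(C)(C)[Si](C)(C)OS(=O)(=O)C(F)(F)F
Why: Silyl triflate silylation of the hindered secondary alcohol, which also prevents relactonisation.

Step 23
Reactants: 34 silylated Weinreb amide
Product: 35 methyl ketone (C3H3–C4(=O)–C5)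
Conditions: MeMgBr, THF, 0 °C; aq. NH4Cl
Reagents that add atoms: methylmagnesium bromide, C[Mg]Br
Why: Weinreb ketone synthesis: the chelated tetrahedral intermediate stops at the methyl ketone.

Step 24
Reactants: 35 methyl ketone
Product: 36 terminal silyl enol ether (C3H2=C4(OSi))
Conditions: LiN(i-Pr)2, THF, −78 °C; t-BuMe2SiCl, DMPU, −78 to −20 °C
Reagents that add atoms: tert-butyldimethylsilyl chloride, CC(C)(C)[Si](C)(C)Cl
Why: Kinetic enolisation at the methyl group (C3) rather than at tertiary C5, followed by O-silylation, gives the terminal enol ether without epimerising C5.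

Step 25
Reactants: 36 silyl enol ether
Product: 37 ring A ketone with Z exocyclic C2=C1(Me)I (iodine cis to C6), C7 silyl ether and C17 vinyl group
Conditions: Ph3PAuCl (10 mol %), AgSbF6 (10 mol %), N-iodosuccinimide, NaHCO3, CH2Cl2, −20 °C to rt, dark
Reagents that add atoms: N-iodosuccinimide, O=C1CCC(=O)N1I
Why: Gold-catalysed 5-exo-dig carbocyclisation of a silyl enol ether onto an alkyne (Conia-ene type) with iodine trapping: C3 attacks C2 anti to the monovalent-gold-bound alkyne and iododeauration with retention places iodine trans to C3 and cis to C6; the β,γ-unsaturated ketone is buffered and carried on at once.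

Step 26
Reactants: 37 iodo ketone
Product: 38 4α-alcohol (OH cis to the C5 methyl; the C4 epimer of what is needed)
Conditions: Li[HB(s-Bu)3], THF, −78 °C; aq. NH4Cl
Reagents that add atoms: none
Why: The bulky borohydride attacks the cyclopentanone from the β face, opposite the C5 methyl and the C6 side chain (held pseudo-axial by allylic strain with iodine), which should give the α alcohol.

Step 27
Reactants: 38 4α-alcohol
Product: 40 4β-alcohol (OH trans to the C5 methyl), via 4-nitrobenzoate 39 (not isolated)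
Conditions: PPh3, diisopropyl azodicarboxylate, 4-nitrobenzoic acid, toluene, 0 °C to rt; then K2CO3, MeOH, rt
Reagents that add atoms: 4-nitrobenzoic acid, OC(=O)c1ccc(cc1)[N+](=O)[O-] (the C4 oxygen)
Why: Mitsunobu inversion: the carboxylate displaces the oxyphosphonium group by SN2 from the open β face, and methanolysis of the ester gives the alcohol of target configuration.

Step 28
Reactants: 40 4β-alcohol
Product: 41 bis(tert-butyldimethylsilyl) ether of the Z vinyl iodide with C17 vinyl group
Conditions: t-BuMe2SiOTf, 2,6-lutidine, CH2Cl2, 0 °C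
Reagents that add atoms: tert-butyldimethylsilyl triflate, CC(C)(C)[Si](C)(C)OS(=O)(=O)C(F)(F)F
Why: Silyl triflate silylation of the secondary alcohol, so that no free hydroxyl consumes borane in the next step.

Step 29
Reactants: 41 bis-silyl vinyl iodide
Product: 43 tetracyclic bis-silyl ether (rings A–D; Z C1=C2), via alkylborane 42 (not isolated)
Conditions: 9-BBN-H (dimer), THF, rt; then slow addition to Pd(dppf)Cl2 (20 mol %), AsPh3 (20 mol %), Cs2CO3, DMF/THF/H2O, 50 °C (final 0.002 M)
Reagents that add atoms: 9-borabicyclo[3.3.1]nonane, B1C2CCCC1CCC2 (its atoms stay only in 42)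
Why: 9-BBN-H adds across the C18=C19 vinyl group only, with boron on terminal C19; zerovalent palladium (formed from the divalent precatalyst) then inserts into the C1–I bond with retention, the base-activated borate transfers C19 to palladium, and reductive elimination forms C19–C1. The closest known reaction type is the intramolecular B-alkyl Suzuki–Miyaura coupling used for medium- and large-ring closure. Ring B closes end to end by reductive elimination from a nine-membered alkyl(alkenyl)palladacycle, helped by the trans-diequatorial C7 and C18 arms on ring C and by high dilution. No stereocentre is formed, and the Z geometry is carried over because oxidative addition and reductive elimination are stereoretentive. The step needs chemoselective hydroboration, secured because the only other olefin is the hindered tetrasubstituted iodoalkene, and it needs transmetalation to outrun β-hydride elimination, for which the wide-bite-angle dppf ligand and AsPh3 are chosen.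

Step 30
Reactants: 43 tetracyclic bis-silyl ether
Product: 44 target diol, (4R,5R,6S,7R,8S,11S,16S,17S; Z olefin) in the labels above
Conditions: Bu4NF, THF, 60 °C
Reagents that add atoms: none
Why: Fluoride removes both silyl ethers; the hindered C7 ether needs warming.

**Compound list**

1 | 3,3-dimethylcyclohexanone | CC1(C)CCCC(=O)C1 | starting material
2 | rac-2,5,5-trimethylcyclohexanone | CC1CCC(C)(C)CC1=O | intermediate
3 | (R)-1-phenylethylamine | C[C@@H](N)c1ccccc1 | starting material
4 | methyl vinyl ketone | CC(=O)C=C | starting material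
5 | (R)-1-phenylethyl imine of 2 (ring methyl centre unfixed) | C[C@@H](N=C1CC(C)(C)CCC1C)c1ccccc1 | intermediate (not isolated)
6 | (R)-1-phenylethyl imine of (S)-2,5,5-trimethyl-2-(3-oxobutyl)cyclohexanone | C[C@@H](N=C1CC(C)(C)CC[C@@]1(C)CCC(C)=O)c1ccccc1 | intermediate (not isolated)
7 | (S)-2,5,5-trimethyl-2-(3-oxobutyl)cyclohexanone | CC(=O)CC[C@]1(C)CCC(C)(C)CC1=O | intermediate (not isolated)
8 | (S)-4a,7,7-trimethyl-4,4a,5,6,7,8-hexahydronaphthalen-2(3H)-one | O=C1CC[C@]2(C)CCC(C)(C)CC2=C1 | intermediate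
9 | trans-decalone: C8 ketone, 17α-CH2OH, 16α-H, 11β-Me | O=C1CC[C@]2(C)CCC(C)(C)C[C@H]2[C@@H]1CO | intermediate
10 | silyl ether of 9 | O=C1CC[C@]2(C)CCC(C)(C)C[C@H]2[C@@H]1CO[Si](C)(C)C(C)(C)C | intermediate
11 | C8=C9 trimethylsilyl enol ether of 10 | C[Si](C)(C)OC1=CC[C@]2(C)CCC(C)(C)C[C@H]2[C@@H]1CO[Si](C)(C)C(C)(C)C | intermediate (not isolated)
12 | C9=C10 enone, C8 ketone | O=C1C=C[C@]2(C)CCC(C)(C)C[C@H]2[C@@H]1CO[Si](C)(C)C(C)(C)C | intermediate
13 | C8 methyl carbinol, C9=C10 (C8 epimers) | CC1(O)C=C[C@]2(C)CCC(C)(C)C[C@H]2[C@@H]1CO[Si](C)(C)C(C)(C)C | intermediate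
14 | C10 ketone, C8(Me)=C9 enone | CC1=CC(=O)[C@]2(C)CCC(C)(C)C[C@H]2[C@@H]1CO[Si](C)(C)C(C)(C)C | intermediate
15 | 10β-allylic alcohol | CC1=C[C@@H](O)[C@]2(C)CCC(C)(C)C[C@H]2[C@@H]1CO[Si](C)(C)C(C)(C)C | intermediate
16 | 10β-(tributylstannyl)methyl ether | CC1=C[C@@H](OC[Sn](CCCC)(CCCC)CCCC)[C@]2(C)CCC(C)(C)C[C@H]2[C@@H]1CO[Si](C)(C)C(C)(C)C | intermediate
17 | 8β-hydroxymethyl-8α-methyl C9=C10 olefin | OC[C@@]1(C)C=C[C@]2(C)CCC(C)(C)C[C@H]2[C@@H]1CO[Si](C)(C)C(C)(C)C | intermediate
18 | saturated C7 alcohol | OC[C@@]1(C)CC[C@]2(C)CCC(C)(C)C[C@H]2[C@@H]1CO[Si](C)(C)C(C)(C)C | intermediate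
19 | C7 aldehyde | O=C[C@@]1(C)CC[C@]2(C)CCC(C)(C)C[C@H]2[C@@H]1CO[Si](C)(C)C(C)(C)C | intermediate
20 | (R)-4-benzyl-1,3-oxazolidin-2-one | O=C1N[C@H](Cc2ccccc2)CO1 | starting material
21 | methyl 4-chloro-4-oxobutanoate | COC(=O)CCC(Cl)=O | starting material
22 | (R)-4-benzyl-3-(4-methoxy-4-oxobutanoyl)-1,3-oxazolidin-2-one | COC(=O)CCC(=O)N1[C@H](Cc2ccccc2)COC1=O | intermediate
23 | syn-aldol adduct (C7 carbinol, C6 imide, methyl ester) | COC(=O)C[C@@H](C(=O)N1[C@H](Cc2ccccc2)COC1=O)[C@@H](O)[C@@]3(C)CC[C@]4(C)CCC(C)(C)C[C@H]4[C@@H]3CO[Si](C)(C)C(C)(C)C | intermediate (not isolated)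
24 | trans-lactone imide | O=C1C[C@@H](C(=O)N2[C@H](Cc3ccccc3)COC2=O)[C@@H](O1)[C@@]4(C)CC[C@]5(C)CCC(C)(C)C[C@H]5[C@@H]4CO[Si](C)(C)C(C)(C)C | intermediate
25 | trans-lactone C6 carboxylic acid | O=C1C[C@@H](C(O)=O)[C@@H](O1)[C@@]2(C)CC[C@]3(C)CCC(C)(C)C[C@H]3[C@@H]2CO[Si](C)(C)C(C)(C)C | intermediate
26 | all-trans C5-methyl lactone acid | O=C1[C@H](C)[C@@H](C(O)=O)[C@@H](O1)[C@@]2(C)CC[C@]3(C)CCC(C)(C)C[C@H]3[C@@H]2CO[Si](C)(C)C(C)(C)C | intermediate
27 | 1-propynylmagnesium bromide | CC#C[Mg]Br | starting material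
28 | N-acyloxy-tetrachlorophthalimide ester of 26 | O=C1[C@H](C)[C@@H](C(=O)ON2C(=O)c3c(Cl)c(Cl)c(Cl)c(Cl)c3C2=O)[C@@H](O1)[C@@]4(C)CC[C@]5(C)CCC(C)(C)C[C@H]5[C@@H]4CO[Si](C)(C)C(C)(C)C | intermediate (not isolated)
29 | all-trans lactone with C6 1-propynyl | O=C1[C@H](C)[C@@H](C#CC)[C@@H](O1)[C@@]2(C)CC[C@]3(C)CCC(C)(C)C[C@H]3[C@@H]2CO[Si](C)(C)C(C)(C)C | intermediate
30 | C18 alcohol | O=C1[C@H](C)[C@@H](C#CC)[C@@H](O1)[C@@]2(C)CC[C@]3(C)CCC(C)(C)C[C@H]3[C@@H]2CO | intermediate
31 | C18 aldehyde | O=C1[C@H](C)[C@@H](C#CC)[C@@H](O1)[C@@]2(C)CC[C@]3(C)CCC(C)(C)C[C@H]3[C@@H]2C=O | intermediate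
32 | C17 vinyl lactone | O=C1[C@H](C)[C@@H](C#CC)[C@@H](O1)[C@@]2(C)CC[C@]3(C)CCC(C)(C)C[C@H]3[C@@H]2C=C | intermediate
33 | C7-hydroxy Weinreb amide | CON(C)C(=O)[C@H](C)[C@@H](C#CC)[C@@H](O)[C@@]1(C)CC[C@]2(C)CCC(C)(C)C[C@H]2[C@@H]1C=C | intermediate
34 | C7-silyloxy Weinreb amide | CON(C)C(=O)[C@H](C)[C@@H](C#CC)[C@@H](O[Si](C)(C)C(C)(C)C)[C@@]1(C)CC[C@]2(C)CCC(C)(C)C[C@H]2[C@@H]1C=C | intermediate
35 | methyl ketone | CC(=O)[C@H](C)[C@@H](C#CC)[C@@H](O[Si](C)(C)C(C)(C)C)[C@@]1(C)CC[C@]2(C)CCC(C)(C)C[C@H]2[C@@H]1C=C | intermediate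
36 | terminal silyl enol ether | C=C(O[Si](C)(C)C(C)(C)C)[C@H](C)[C@@H](C#CC)[C@@H](O[Si](C)(C)C(C)(C)C)[C@@]1(C)CC[C@]2(C)CCC(C)(C)C[C@H]2[C@@H]1C=C | intermediate
37 | ring A ketone with Z-(1-iodoethylidene) group | C/C(I)=C1\CC(=O)[C@H](C)[C@@H]1[C@@H](O[Si](C)(C)C(C)(C)C)[C@@]2(C)CC[C@]3(C)CCC(C)(C)C[C@H]3[C@@H]2C=C | intermediate
38 | 4α-alcohol | C/C(I)=C1\C[C@H](O)[C@H](C)[C@@H]1[C@@H](O[Si](C)(C)C(C)(C)C)[C@@]2(C)CC[C@]3(C)CCC(C)(C)C[C@H]3[C@@H]2C=C | intermediate
39 | 4β-(4-nitrobenzoate) | C/C(I)=C1\C[C@@H](OC(=O)c2ccc(cc2)[N+](=O)[O-])[C@H](C)[C@@H]1[C@@H](O[Si](C)(C)C(C)(C)C)[C@@]3(C)CC[C@]4(C)CCC(C)(C)C[C@H]4[C@@H]3C=C | intermediate (not isolated)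
40 | 4β-alcohol | C/C(I)=C1\C[C@@H](O)[C@H](C)[C@@H]1[C@@H](O[Si](C)(C)C(C)(C)C)[C@@]2(C)CC[C@]3(C)CCC(C)(C)C[C@H]3[C@@H]2C=C | intermediate
41 | bis-silyl ether, Z vinyl iodide, C17 vinyl | C/C(I)=C1\C[C@@H](O[Si](C)(C)C(C)(C)C)[C@H](C)[C@@H]1[C@@H](O[Si](C)(C)C(C)(C)C)[C@@]2(C)CC[C@]3(C)CCC(C)(C)C[C@H]3[C@@H]2C=C | intermediate
42 | C19 B-alkyl-9-BBN | C/C(I)=C1\C[C@@H](O[Si](C)(C)C(C)(C)C)[C@H](C)[C@@H]1[C@@H](O[Si](C)(C)C(C)(C)C)[C@@]2(C)CC[C@]3(C)CCC(C)(C)C[C@H]3[C@@H]2CCB4C5CCCC4CCC5 | intermediate (not isolated)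
43 | bis-silyl ether of the target | C/C1=C2\C[C@@H](O[Si](C)(C)C(C)(C)C)[C@H](C)[C@@H]2[C@@H](O[Si](C)(C)C(C)(C)C)[C@@]2(C)CC[C@]3(C)CCC(C)(C)C[C@H]3[C@@H]2CC1 | intermediate
44 | CNP0213887.1 | C/C1=C2\C[C@@H](O)[C@H](C)[C@@H]2[C@@H](O)[C@@]2(C)CC[C@]3(C)CCC(C)(C)C[C@H]3[C@@H]2CC1 | target

**Totals**

Total step count: 30. Longest linear sequence: 29 steps (steps 1–12 and 14–30, from 1); step 13 is a one-step branch that makes imide 22.

**Steps most likely to fail**

Step 29. Transmetalation of the hindered alkylborane inside the nine-membered palladacycle may be too slow, so that protodeboronation, β-hydride elimination or intermolecular coupling takes over. The fallback sets out from 41. Hydroboration with 9-BBN-H followed by oxidative work-up (NaOH, H2O2) would give the primary C19 alcohol F1. Iodination with I2, PPh3 and imidazole would give the primary iodide F2. Zinc dust with LiCl in THF at 40 °C, to which alkenyl iodides are inert, would give the alkylzinc iodide F3. An intramolecular Negishi coupling (Pd(OAc)2, SPhos, THF/NMP, high dilution) then forms the same C19–C1 bond and comes back to the route at 43.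

Step 25. N-Iodosuccinimide may iodinate the silyl enol ether at C3 before gold closes the ring, or protonation of the alkenylgold may outrun iodination; closure through C1 to a six-membered ring is a further risk that ligand choice on gold has to suppress. The fallback sets out from 36. HgCl2 with (Me3Si)2NH in CH2Cl2 would effect the same anti addition of C3 and metal across the alkyne but stop at the isolable alkenylmercury chloride F4, with no electrophilic iodine present while the C–C bond forms. Iododemercuration with I2 in CH2Cl2 at 0 °C (retention) then comes back to the route at 37.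

Step 17. Capture of the congested secondary C6 radical by nickel may be slow, so that hydrogen-atom abstraction or dimerisation wins. The fallback sets out from 25, before the C5 methylation. BH3·SMe2 would reduce the acid chemoselectively to the hydroxymethyl lactone F5. Dess–Martin periodinane would give the aldehyde F6. Lithiated Me3SiCHN2 at −78 °C (Colvin rearrangement) would homologate it to the ethynyl lactone F7. LiN(i-Pr)2 (2.2 equiv) and MeI with DMPU would then methylate the acetylide and, trans to it, the lactone enolate, coming back to the route at 29.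

**Further compounds**

F1 | step 29 | C19 primary alcohol of the bis-silyl vinyl iodide | C/C(I)=C1\C[C@@H](O[Si](C)(C)C(C)(C)C)[C@H](C)[C@@H]1[C@@H](O[Si](C)(C)C(C)(C)C)[C@@]2(C)CC[C@]3(C)CCC(C)(C)C[C@H]3[C@@H]2CCO
F2 | step 29 | C19 primary iodide | C/C(I)=C1\C[C@@H](O[Si](C)(C)C(C)(C)C)[C@H](C)[C@@H]1[C@@H](O[Si](C)(C)C(C)(C)C)[C@@]2(C)CC[C@]3(C)CCC(C)(C)C[C@H]3[C@@H]2CCI
F3 | step 29 | C19 alkylzinc iodide | C/C(I)=C1\C[C@@H](O[Si](C)(C)C(C)(C)C)[C@H](C)[C@@H]1[C@@H](O[Si](C)(C)C(C)(C)C)[C@@]2(C)CC[C@]3(C)CCC(C)(C)C[C@H]3[C@@H]2CC[Zn]I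
F4 | step 25 | Z alkenylmercury chloride (HgCl on C1, cis to C6) | C/C([Hg]Cl)=C1\CC(=O)[C@H](C)[C@@H]1[C@@H](O[Si](C)(C)C(C)(C)C)[C@@]2(C)CC[C@]3(C)CCC(C)(C)C[C@H]3[C@@H]2C=C
F5 | step 17 | trans-lactone with C6 hydroxymethyl | O=C1C[C@@H](CO)[C@@H](O1)[C@@]2(C)CC[C@]3(C)CCC(C)(C)C[C@H]3[C@@H]2CO[Si](C)(C)C(C)(C)C
F6 | step 17 | trans-lactone with C6 formyl | O=C1C[C@@H](C=O)[C@@H](O1)[C@@]2(C)CC[C@]3(C)CCC(C)(C)C[C@H]3[C@@H]2CO[Si](C)(C)C(C)(C)C
F7 | step 17 | trans-lactone with C6 ethynyl | O=C1C[C@@H](C#C)[C@@H](O1)[C@@]2(C)CC[C@]3(C)CCC(C)(C)C[C@H]3[C@@H]2CO[Si](C)(C)C(C)(C)C
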